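A direct plan would build ring C (the 4-pyranone ring of the chromone) first and would reach 7-methoxy-5-methyl-2-(methylsulfonyl)-4H-chromen-4-one A1 from a 2-hydroxyacetophenone through a thione, a sulfide and a sulfone. The sulfonyl group of A1 would be displaced by the lithiated methyl group of 4-(benzyloxy)-6-methyl-2H-pyran-2-one A2 to give the CH2-bridged chromone–pyranone A3 as the substrate for the last carbon–carbon bond. The aryne released from 3,5-dimethoxy-2-(trimethylsilyl)phenyl trifluoromethanesulfonate A4 would then be inserted into the C-2–CH2 bond of A3 to place ring B (the resorcinol ring), before a global ether cleavage.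
Its weakest steps would be:
(a) the aryne insertion, in which the aryne from A4 would have to enter the C-2–CH2 σ-bond of A3 without precedent at a vinylogous acyl carbon: it needs a strained 4-exo closure onto the weakly electrophilic C-2 and competes with plain C-arylation of the carbanion and with [4+2] addition of the aryne to the pyranone;
(b) the thione–sulfide–sulfone sequence: the three steps to A1 would only install a leaving group at C-2 and form no bond of the skeleton;
(c) the sulfone displacement: product A3 is far more acidic than lithiated A2 as the nucleophile, so a full extra equivalent of the prepared carbanion would be spent as base and over-addition would threaten.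

**Retrosynthetic overview**
Ring C is cut into three components: an iodo-orcinol (ring A with O-1 and C-4a), carbon monoxide (C-4) and a terminal arylalkyne (C-2, C-3, ring B and the benzyl-protected 2-pyranone). One palladium-catalysed carbonylative annulation forms C-4a–C-4, C-4–C-3 and O-1–C-2.
The feature used is C-1' of ring B, flanked by O-2' and the C-6' CH2 arm: the C-2–C-1' bond is made earlier as an aryl–alkyne bond, where the linear partner does not feel the two ortho groups. The iodide sits there by iodination of 3,5-dimethoxyphenylacetic acid, and the C-6'–CH2 bond is bought.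
Ring order: the 2-pyranone is closed first (acylketene lactonisation of a keto-dioxinone grown on the acetic acid arm), ring C last; rings A and B are bought.
The design needs no aryne insertion, carries no leaving group on a chromone (the chromone exists only after the key step) and spends no sacrificial carbanion.

Key step: step 7

Remark: the target has no stereocentre, and the lactone ring is treated as the 4-hydroxy-2H-pyran-2-one tautomer of the given SMILES.

**Step 1**
Reactants: 1 2-(3,5-dimethoxyphenyl)acetic acid
Product: 2 2-(2-iodo-3,5-dimethoxyphenyl)acetic acid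
Conditions: NIS (1.05 equiv), MeCN, 0 °C to rt, dark
Reagents that add atoms: N-iodosuccinimide, O=C1CCC(=O)N1I
Why: Electrophilic aromatic iodination should take the position ortho to the CH2CO2H arm and para to a methoxy group (two equivalent sites) and not the more crowded position between the two methoxy groups, which places the iodine on the future C-1' of ring B.

**Step 2**
Reactants: 2 2-(2-iodo-3,5-dimethoxyphenyl)acetic acid; 3 2,2,6-trimethyl-4H-1,3-dioxin-4-one (2.5 equiv)
Product: 6 6-[3-(2-iodo-3,5-dimethoxyphenyl)-2-oxopropyl]-2,2-dimethyl-4H-1,3-dioxin-4-one, via acid chloride 4 (not isolated), via lithium dienolate 5 (not isolated)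
Conditions: 2, (COCl)2, cat. DMF, CH2Cl2, 0 °C to rt, evaporation; 3, LiN(SiMe3)2 (2.5 equiv), THF, −78 °C; then 4, −78 °C; AcOH, aq. NH4Cl
Reagents that add atoms: none
Why: The γ-carbon of the dioxinone dienolate should be acylated by the acid chloride (Claisen-type vinylogous acylation), the excess dienolate taking up the acidic proton of the product, and any arylketene formed from 4 by dehydrochlorination is captured by the same dienolate at carbon to give the same enolate.

**Step 3**
Reactants: 6 6-[3-(2-iodo-3,5-dimethoxyphenyl)-2-oxopropyl]-2,2-dimethyl-4H-1,3-dioxin-4-one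
Product: 8 4-hydroxy-6-[(2-iodo-3,5-dimethoxyphenyl)methyl]-2H-pyran-2-one, via acylketene 7 (not isolated)
Conditions: PhMe, 110 °C
Reagents that add atoms: none
Why: Thermal retro-[4+2] loss of acetone from the dioxinone should give acylketene 7, whose ketene carbon is captured by the enol oxygen of the δ-ketone (acylketene lactonisation) to close the 4-hydroxy-2-pyranone ring, the usual fate of keto-dioxinones heated without an external nucleophile.

**Step 4**
Reactants: 8 4-hydroxy-6-[(2-iodo-3,5-dimethoxyphenyl)methyl]-2H-pyran-2-one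
Product: 9 4-(benzyloxy)-6-[(2-iodo-3,5-dimethoxyphenyl)methyl]-2H-pyran-2-one
Conditions: BnOH (1.2 equiv), PPh3, DIAD, THF, 0 °C to rt
Reagents that add atoms: benzyl alcohol, OCc1ccccc1
Why: Mitsunobu O-alkylation of the acidic vinylogous acid should benzylate the 4-oxygen under neutral conditions, so that the acidic CH2 bridge is not alkylated and the pyranone cannot act as a nucleophile in the palladium steps.

**Step 5**
Reactants: 9 4-(benzyloxy)-6-[(2-iodo-3,5-dimethoxyphenyl)methyl]-2H-pyran-2-one
Product: 11 4-(benzyloxy)-6-[(2-ethynyl-3,5-dimethoxyphenyl)methyl]-2H-pyran-2-one, via silylalkyne 10 (not isolated)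
Conditions: HC≡CSiMe3 (2 equiv), PdCl2(PPh3)2 (5 mol %), CuI (10 mol %), Et3N (3 equiv), THF, 60 °C; then AcOH, Bu4NF, 0 °C
Reagents that add atoms: ethynyltrimethylsilane, C#C[Si](C)(C)C
Why: Sonogashira coupling at the aryl iodide should succeed in spite of the two ortho substituents because the alkyne partner is linear, and fluoride buffered with acetic acid removes the silyl group without touching the pyranone or the acidic CH2 bridge.

**Step 6**
Reactants: 12 5-methylbenzene-1,3-diol (orcinol)
Product: 13 4-iodo-5-methylbenzene-1,3-diol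
Conditions: ICl (1.0 equiv), Et2O, 0 °C
Reagents that add atoms: iodine monochloride, ClI
Why: Electrophilic iodination under non-basic conditions should go para to one hydroxyl and ortho to the other (C-4, two equivalent sites), as in the ICl iodination of resorcinol to 4-iodoresorcinol and in the C-4 formylation and acylation of orcinol, the position between the hydroxyls being taken mainly under aqueous base.

**Step 7**
Reactants: 11 4-(benzyloxy)-6-[(2-ethynyl-3,5-dimethoxyphenyl)methyl]-2H-pyran-2-one; 13 4-iodo-5-methylbenzene-1,3-diol (1.2 equiv)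
Product: 16 2-{2-[(4-benzyloxy-2-oxo-2H-pyran-6-yl)methyl]-4,6-dimethoxyphenyl}-7-hydroxy-5-methyl-4H-chromen-4-one, via ynone 14 (not isolated), via enaminone 15 (not isolated)
Conditions: PdCl2(dppf) (5 mol %), CO (5 bar), Et2NH (4 equiv), MeCN, 70 °C, no copper salt
Reagents that add atoms: carbon monoxide, [C-]#[O+]
Why: Oxidative addition of zerovalent palladium into the C–I bond of 13, CO insertion to the aroylpalladium iodide and coupling with the terminal alkyne of 11 (carbonylative Sonogashira coupling) should give ynone 14; diethylamine adds to its β-carbon to give enaminone 15, and the ortho-hydroxyl then displaces the amine by addition–elimination to close ring C. The reaction type is the known palladium-catalysed carbonylative annulation of 2-iodophenols with terminal arylacetylenes to flavones, applied here to a hindered pair. Ring C is closed in the 6-endo sense (oxygen to the alkyne carbon remote from the carbonyl), the amine adduct ruling out the 5-exo closure to an aurone. No stereocentre is formed. The step needs CO insertion to outrun direct alkynylation of the aryl–palladium species (which would end in a 2-arylbenzofuran) and alkyne capture of the acylpalladium to outrun aminolysis to the diethylamide: the first is secured by the electron-rich, di-ortho-substituted aryl–palladium bond, the CO pressure and the absence of copper, the second by the hindered 2,6-disubstituted aroyl group and the small excess of amine. Only the hydroxyl ortho to iodine can reach the ynone, so the second hydroxyl of 13 ends as the free 7-OH, and the benzyl ether keeps the pyranone from acting as a nucleophile.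

**Step 8**
Reactants: 16 2-{2-[(4-benzyloxy-2-oxo-2H-pyran-6-yl)methyl]-4,6-dimethoxyphenyl}-7-hydroxy-5-methyl-4H-chromen-4-one
Product: 17 2-{2,4-dihydroxy-6-[(4-hydroxy-2-oxo-2H-pyran-6-yl)methyl]phenyl}-7-hydroxy-5-methyl-4H-chromen-4-one (CNP0309284.0)
Conditions: BBr3 (8 equiv), pentamethylbenzene (3 equiv), CH2Cl2, −78 °C to rt; MeOH, then H2O
Reagents that add atoms: none
Why: Lewis-acid ether cleavage should remove the two aryl methyl ethers by bromide attack on the boron-complexed ethers and the benzyl vinylogous ester by ionisation to a benzyl cation that pentamethylbenzene traps (Friedel–Crafts alkylation), the chromone and the 4-hydroxy-2-pyranone being stable to BBr3.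

**Compound list**
1 | 2-(3,5-dimethoxyphenyl)acetic acid | COc1cc(CC(=O)O)cc(OC)c1 | starting material
2 | 2-(2-iodo-3,5-dimethoxyphenyl)acetic acid | COc1cc(CC(=O)O)c(I)c(OC)c1 | intermediate
3 | 2,2,6-trimethyl-4H-1,3-dioxin-4-one | CC1=CC(=O)OC(C)(C)O1 | starting material
4 | 2-(2-iodo-3,5-dimethoxyphenyl)acetyl chloride (acid chloride) | COc1cc(CC(=O)Cl)c(I)c(OC)c1 | intermediate
5 | lithium 2,2-dimethyl-6-methylidene-6H-1,3-dioxin-4-olate (lithium dienolate) | [Li+].[O-]C1=CC(=C)OC(C)(C)O1 | intermediate
6 | 6-[3-(2-iodo-3,5-dimethoxyphenyl)-2-oxopropyl]-2,2-dimethyl-4H-1,3-dioxin-4-one | COc1cc(CC(=O)CC2=CC(=O)OC(C)(C)O2)c(I)c(OC)c1 | intermediate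
7 | 6-(2-iodo-3,5-dimethoxyphenyl)hex-1-ene-1,3,5-trione (acylketene) | COc1cc(CC(=O)CC(=O)C=C=O)c(I)c(OC)c1 | intermediate
8 | 4-hydroxy-6-[(2-iodo-3,5-dimethoxyphenyl)methyl]-2H-pyran-2-one | COc1cc(Cc2cc(O)cc(=O)o2)c(I)c(OC)c1 | intermediate
9 | 4-(benzyloxy)-6-[(2-iodo-3,5-dimethoxyphenyl)methyl]-2H-pyran-2-one | COc1cc(Cc2cc(OCc3ccccc3)cc(=O)o2)c(I)c(OC)c1 | intermediate
10 | 4-(benzyloxy)-6-({3,5-dimethoxy-2-[(trimethylsilyl)ethynyl]phenyl}methyl)-2H-pyran-2-one (silylalkyne) | COc1cc(Cc2cc(OCc3ccccc3)cc(=O)o2)c(C#C[Si](C)(C)C)c(OC)c1 | intermediate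
11 | 4-(benzyloxy)-6-[(2-ethynyl-3,5-dimethoxyphenyl)methyl]-2H-pyran-2-one | COc1cc(Cc2cc(OCc3ccccc3)cc(=O)o2)c(C#C)c(OC)c1 | intermediate
12 | 5-methylbenzene-1,3-diol (orcinol) | Cc1cc(O)cc(O)c1 | starting material
13 | 4-iodo-5-methylbenzene-1,3-diol | Cc1cc(O)cc(O)c1I | intermediate
14 | 4-(benzyloxy)-6-({2-[3-(2,4-dihydroxy-6-methylphenyl)-3-oxoprop-1-yn-1-yl]-3,5-dimethoxyphenyl}methyl)-2H-pyran-2-one (ynone) | Cc1cc(O)cc(O)c1C(=O)C#Cc1c(OC)cc(OC)cc1Cc1cc(OCc2ccccc2)cc(=O)o1 | intermediate
15 | (E)-3-(diethylamino) adduct of ynone 14 at its β-carbon (enaminone) | CCN(CC)/C(=C/C(=O)c1c(C)cc(O)cc1O)c1c(OC)cc(OC)cc1Cc1cc(OCc2ccccc2)cc(=O)o1 | intermediate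
16 | 2-{2-[(4-benzyloxy-2-oxo-2H-pyran-6-yl)methyl]-4,6-dimethoxyphenyl}-7-hydroxy-5-methyl-4H-chromen-4-one | Cc1cc(O)cc2oc(-c3c(OC)cc(OC)cc3Cc3cc(OCc4ccccc4)cc(=O)o3)cc(=O)c12 | intermediate
17 | 2-{2,4-dihydroxy-6-[(4-hydroxy-2-oxo-2H-pyran-6-yl)methyl]phenyl}-7-hydroxy-5-methyl-4H-chromen-4-one | Cc1cc(O)cc2oc(-c3c(O)cc(O)cc3Cc3cc(O)cc(=O)o3)cc(=O)c12 | target

**Step count and risks**
Total steps: 8. Longest linear sequence: 7 (steps 1, 2, 3, 4, 5, 7, 8).

Steps most likely to fail:

1. Step 7 (carbonylative annulation). CO insertion may be outrun by direct alkynylation of the aryl–palladium species, which leads on to a benzofuran. The acylpalladium may be taken by diethylamine as the amide. Oxidative addition at the electron-rich, di-ortho-substituted iodide may be slow, and on long heating the amine may attack the alkoxypyranone. Fallback, from 11 and back at 16: the carbonyl carbon would be brought in with ring A instead of as CO. Purchased 2,4-dihydroxy-6-methylbenzoic acid F1 would be acetylated with Ac2O in pyridine to 2,4-diacetoxy-6-methylbenzoic acid F2 and then converted with (COCl)2 into 2,4-diacetoxy-6-methylbenzoyl chloride F3 in CH2Cl2. Acyl Sonogashira coupling of F3 with 11 (PdCl2(PPh3)2, CuI, Et3N, THF, rt) would give 4-{3-[2-({4-(benzyloxy)-2-oxo-2H-pyran-6-yl}methyl)-4,6-dimethoxyphenyl]prop-2-ynoyl}-5-methyl-1,3-phenylene diacetate F4 as an ynone that already holds C-4. Et2NH in MeCN at rt to 40 °C would then cleave both acetates of F4 by aminolysis and close ring C through the amine adduct, to give 16.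

2. Step 6 (iodination of orcinol). Iodination may also occur between the two hydroxyls or twice, and the electron-rich iodoresorcinol may lose or shift its iodine under the acid that is set free. Fallback, from 12 and back at 13: the hydroxyls would be masked so that crowding governs the site. 12 would be O-methylated with Me2SO4 and K2CO3 in acetone to 1,3-dimethoxy-5-methylbenzene F5 (this ether is also sold). NIS in MeCN would convert F5 into 2-iodo-1,5-dimethoxy-3-methylbenzene F6 because the position between the two methoxy groups is the hindered one, and BBr3 in CH2Cl2 at −78 to 0 °C would demethylate F6 to 13.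

3. Step 2 (acylation of the dioxinone dienolate). The arylacetyl chloride may be dehydrochlorinated to a ketene that dimerises, or the dienolate may be acylated at oxygen. Fallback, from 2 and back at 8, in place of steps 2 and 3: 2 would be converted with 1,1'-carbonyldiimidazole and MeNH(OMe)·HCl into 2-(2-iodo-3,5-dimethoxyphenyl)-N-methoxy-N-methylacetamide F7 in CH2Cl2. The dianion of tert-butyl acetoacetate (NaH, then n-BuLi, THF, 0 °C, in excess) would be acylated by F7 to give tert-butyl 6-(2-iodo-3,5-dimethoxyphenyl)-3,5-dioxohexanoate F8 after work-up; amide that is only enolised would be recovered. CF3CO2H and (CF3CO)2O in CH2Cl2 would lactonise F8 with loss of isobutene to 8.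

**Further compounds**
F1 | step 7 | 2,4-dihydroxy-6-methylbenzoic acid | Cc1cc(O)cc(O)c1C(=O)O
F2 | step 7 | 2,4-diacetoxy-6-methylbenzoic acid | CC(=O)Oc1cc(C)c(C(=O)O)c(OC(C)=O)c1
F3 | step 7 | 2,4-diacetoxy-6-methylbenzoyl chloride | CC(=O)Oc1cc(C)c(C(=O)Cl)c(OC(C)=O)c1
F4 | step 7 | 4-{3-[2-({4-(benzyloxy)-2-oxo-2H-pyran-6-yl}methyl)-4,6-dimethoxyphenyl]prop-2-ynoyl}-5-methyl-1,3-phenylene diacetate | CC(=O)Oc1cc(C)c(C(=O)C#Cc2c(OC)cc(OC)cc2Cc2cc(OCc3ccccc3)cc(=O)o2)c(OC(C)=O)c1
F5 | step 6 | 1,3-dimethoxy-5-methylbenzene | COc1cc(C)cc(OC)c1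
F6 | step 6 | 2-iodo-1,5-dimethoxy-3-methylbenzene | COc1cc(C)c(I)c(OC)c1
F7 | step 2 | 2-(2-iodo-3,5-dimethoxyphenyl)-N-methoxy-N-methylacetamide | COc1cc(CC(=O)N(C)OC)c(I)c(OC)c1
F8 | step 2 | tert-butyl 6-(2-iodo-3,5-dimethoxyphenyl)-3,5-dioxohexanoate | COc1cc(CC(=O)CC(=O)CC(=O)OC(C)(C)C)c(I)c(OC)c1
A1 | direct plan | 7-methoxy-5-methyl-2-(methylsulfonyl)-4H-chromen-4-one | COc1cc(C)c2c(c1)oc(S(C)(=O)=O)cc2=O
A2 | direct plan | 4-(benzyloxy)-6-methyl-2H-pyran-2-one | Cc1cc(OCc2ccccc2)cc(=O)o1
A3 | direct plan | 2-{[4-(benzyloxy)-2-oxo-2H-pyran-6-yl]methyl}-7-methoxy-5-methyl-4H-chromen-4-one | COc1cc(C)c2c(c1)oc(Cc1cc(OCc3ccccc3)cc(=O)o1)cc2=O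
A4 | direct plan | 3,5-dimethoxy-2-(trimethylsilyl)phenyl trifluoromethanesulfonate | COc1cc(OS(=O)(=O)C(F)(F)F)c([Si](C)(C)C)c(OC)c1
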